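The numbers in the tables stem from a simulated flask with made-up constants; noise was put on by code.

Time is the setting I trust least in these flasks, so I read the earlier runs for rates, not for amounts.

| flask | substrate | reagent | remark | time |
|---|---|---|---|---|
| north-east | 0.050 M | 0.10 M | run made earlier |  |
| north | 0.025 M | 0.10 M | run made earlier |  |
| west | 0.038 M | 0.10 M | run made earlier |  |
| oak | 0.050 M | 0.100 M | everything together at the start | 2.0 h |
| birch | 0.050 M (fed, over 80 min) | 0.100 M | all else is in the flask from the start; the feed brings no volume worth counting | 2.0 h |
| alder | 0.050 M | 0.100 M (fed, over 80 min) | all else is in the flask from the start; the feed brings no volume worth counting | 2.0 h |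
| cedar | 0.050 M (in portions, 5, over 80 min) | 0.100 M | first portion at the start, last at 80 min | 2.0 h |

| run | time / min | target / % | substrate / % |
|---|---|---|---|
| north-east | 6.00 | 19 | 41 |
| north-east | 20.0 | 61 | 2 |
| north-east | 30.0 | 72 | 0 |
| north-east | 50.0 | 84 | 0 |
| north-east | 80.0 | 89 | 0 |
| north | 10.0 | 39 | 18 |
| north | 30.0 | 74 | 6 |
| north | 60.0 | 91 | 0 |
| north | 80.0 | 92 | 0 |
| north | 120 | 96 | 0 |
| west | 10.0 | 36 | 19 |
| west | 30.0 | 72 | 0 |
| west | 60.0 | 90 | 0 |
| west | 80.0 | 91 | 0 |
| west | 120 | 92 | 0 |

(each reading ± 2 percentage points)

- the analysis behind the earlier runs scatters by 2 percentage points, standard deviation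

- the flask that comes out highest in amount of target, in percent of the substrate charged, or "all alike" when all lie within 1.5 percentage points (oak / birch / alder / cedar / all alike)
- target at the end, in percent of the substrate charged, oak
- target at the end, in percent of the substrate charged, birch
- target at the end, in percent of the substrate charged, alder
- target at the end, in percent of the substrate charged, cedar

Call the pool whatever of the charge is neither substrate nor target, and let κ be the rise of target per minute divided by the mean pool over a stretch. It is a clearing rate, pseudo-first-order with reagent folded in. In the north-east run, whose charges are oak's, target rises by 0.0300 /min of the charge between 6.00 min and 20.0 min, but by 0.00167 /min between 50.0 min and 80.0 min, a fall by a factor 18.0. The shrinking pool gives a factor 2.85. The rest is κ itself, which goes from 0.0779 /min to 0.0123 /min, a reading that hangs on a late rise of 5 percentage points.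

The north run, with half the substrate, shows κ falling too, by a factor 4.33. So I treat κ as fading on the clock, at λ = 0.0354 /min, a half-life of 19.6 min, and I suspect reagent of losing itself.

The clearing still to come for material entering at time t is then R(t) = κ(t)/λ, the remaining clearing; at the start I extrapolate it to 3.49, and on this reckoning a share exp(−R) of that material stays short of target. Averaged over the feed, my reckoning puts birch near 57.7%, a figure that counts clearing beyond the stop at 2.0 h. Oak, with the charges of the north-east run, should stand near the 89% read there at 80.0 min. Alder's reagent goes in over 80 min, longer than that half-life, so I put alder first, without a figure.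

The forecast differs: it names birch, with oak 90.5%, birch 93.5%, alder 87% and cedar 92.5%, holding that “Feeding substrate therefore keeps concentrations low”.

The flasks give oak 89.3%, birch 53.8%, alder 94.2% and cedar 56.4%, with alder highest.

    2 reagent → homo dimer (k = 0.00540 /M/s)
    substrate → intermediate (k = 0.00260 /s)
    substrate + intermediate → side product (k = 0.00120 /M/s)
    substrate ⇌ dormant form (K = 1.30, k = 9.30 × 10⁻⁵ /s)
    reagent + intermediate → target (k = 0.0290 /M/s)

In alder at 0.0720 h, reagent goes into target 13 times as fast as into homo dimer, and alder ends with homo dimer at 0.0183 M. Birch ends with homo dimer at 0.0360 M, which at two reagent each is 72.0% of the reagent charge, with 1.10% of that charge left and intermediate standing at 42.6%. The remaining clearing, taken at cedar's 5 evenly spaced portions, gives 57.7%, and cedar stands at 56.4%.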